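**Retrosynthetic overview**

1. The target is a trans-4-aryl-5-methoxy-1-tetralol. C1–OH is taken back to a ketone (reduced by asymmetric transfer hydrogenation), and the naphthol ring (ring C) to an 8-methoxy-1-tetralone ring that is aromatized last.
2. Ring B is cut at C3–C4 and C1–C8a. A Rh-catalysed (3+3) annulation of arylboronate-enone 4 with cyclopropanone (the C1–C2–C3 unit, released from 5) should form both bonds and the C4 stereocentre in one operation.
3. Enabling feature: C4 is attached to C2' of a ring that carries oxygen on C1'. Carried as the tetralone, C2'=C4 is an exocyclic enone with C4 as its electrophilic β-carbon. Boron on C8a (meta to the ring A OMe, where Friedel–Crafts chemistry would not go) makes that ring carbon the nucleophile for C1.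
4. Enone 4 comes from Claisen–Schmidt condensation of 8-methoxy-1-tetralone (1) with 2-bromo-6-methoxybenzaldehyde (2), then Miyaura borylation.
5. Ring order: rings A and C/D are bought, ring B is closed in step 3, ring C is aromatized in step 5.

Key step: step 3

Remark: C1–C8a are the tetralol locants of the target (ring A = its benzo ring, ring B = the C1–C4 ring); primed locants belong to the naphthalene unit (ring C = the C1'–C4' ring). It is assumed that one enantiomer of the commercial diene ligand delivers (4R) in step 3; the (R,R) form is written provisionally and the antipode is used if the first run shows the opposite sense.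

**Route**

Step 1
Reactants: 1 8-methoxy-3,4-dihydronaphthalen-1(2H)-one; 2 2-bromo-6-methoxybenzaldehyde
Product: 3 (E)-2-[(2-bromo-6-methoxyphenyl)methylidene]-8-methoxy-3,4-dihydronaphthalen-1(2H)-one
Conditions: KOH (0.3 equiv), EtOH, rt
Reagents that add atoms: none
Why: Claisen–Schmidt (crossed aldol) condensation in which 1 has a single enolisable α-CH2 and 2 has no α-hydrogen, so only the cross product can form, and dehydration should give the thermodynamically preferred E-enone (aryl anti to C=O) without creating a stereocentre.

Step 2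
Reactants: 3 (E)-2-[(2-bromo-6-methoxyphenyl)methylidene]-8-methoxy-3,4-dihydronaphthalen-1(2H)-one
Product: 4 (E)-8-methoxy-2-{[2-methoxy-6-(4,4,5,5-tetramethyl-1,3,2-dioxaborolan-2-yl)phenyl]methylidene}-3,4-dihydronaphthalen-1(2H)-one
Conditions: B2pin2 (1.3 equiv), Pd(dppf)Cl2 (3 mol %), KOAc (3 equiv), 1,4-dioxane, 90 °C
Reagents that add atoms: bis(pinacolato)diboron, CC1(C)OB(OC1(C)C)B1OC(C)(C)C(C)(C)O1
Why: Miyaura borylation, in which Pd(0) inserts into the aryl C–Br bond and acetate mediates transfer of Bpin from B2pin2 under weakly basic conditions that should leave the enone and the aryl ethers untouched and avoid Suzuki homocoupling.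

Step 3
Reactants: 4 (E)-8-methoxy-2-{[2-methoxy-6-(4,4,5,5-tetramethyl-1,3,2-dioxaborolan-2-yl)phenyl]methylidene}-3,4-dihydronaphthalen-1(2H)-one; 5 (1-ethoxycyclopropoxy)trimethylsilane
Product: 10 (4R)-5-methoxy-4-[(2RS)-8-methoxy-1-oxo-1,2,3,4-tetrahydronaphthalen-2-yl]-3,4-dihydronaphthalen-1(2H)-one as a mixture of C2' epimers, via cyclopropanone 6 (not isolated), via rhodium cyclopropanolate 7 (not isolated), via alkylrhodium ketone 8 (not isolated), via rhodium enolate 9 (not isolated)
Conditions: [RhCl(C2H4)2]2 (2.5 mol %), (R,R)-Ph-bod* (6 mol %), K3PO4 (0.3 equiv), MeOH (5 equiv), toluene, 50 °C; 5 (2 equiv) added over 4 h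
Reagents that add atoms: none
Why: Proposed new method: two Rh(I) elementary steps that are each known are coupled into a (3+3) annulation: cyclopropanone 6, released from 5 by methoxide (desilylation, loss of ethoxide), takes up the aryl–rhodium formed from 4 by B-to-Rh transmetalation (1,2-addition, C8a–C1 bond, cyclopropanolate 7), and strain-driven β-carbon elimination opens 7 to the ketone-chelated alkylrhodium (homoenolate) 8. The Rh–C3 bond of 8 then inserts the facing exocyclic enone C4=C2' in a 6-exo-trig syn-1,4-addition (C3–C4 bond, ring B closed) to give the oxa-π-allyl rhodium 9, which methanol protonates to 10 with return of Rh–OMe. The closest known reactions are the Rh-catalysed addition of arylboron reagents to cyclobutanones followed by β-carbon elimination of the rhodium alkoxide, and the Rh/chiral-diene 1,4-addition to enones. C4 is the only stereocentre that matters and should be set in the enone insertion by the chiral diene on rhodium, which selects the enone face; C2' forms unselectively and is erased in step 5. The step needs the aryl–rhodium to prefer the strained C=O over the enone of a second molecule, insertion to outrun β-hydride elimination of 8, and ring closure at the ring carbon meta to OMe; the hindered trisubstituted E-enone, the five-membered O→Rh chelate combined with the six-membered transition state, and the boron on C8a should secure these.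

Step 4
Reactants: 10 (4R)-5-methoxy-4-[(2RS)-8-methoxy-1-oxo-1,2,3,4-tetrahydronaphthalen-2-yl]-3,4-dihydronaphthalen-1(2H)-one
Product: 11 (1S,4R)-5-methoxy-4-[(2RS)-8-methoxy-1-oxo-1,2,3,4-tetrahydronaphthalen-2-yl]-1,2,3,4-tetrahydronaphthalen-1-ol
Conditions: RuCl[(S,S)-TsDPEN](p-cymene) (2 mol %), HCO2H/Et3N (5:2), CH2Cl2, 25 °C
Reagents that add atoms: none
Why: Noyori–Ikariya asymmetric transfer hydrogenation, in which the (S,S)-TsDPEN–Ru hydride should deliver hydrogen to the face that gives (S)-1-tetralols, so C1 is set by the catalyst trans to the C4 substituent for either C2' epimer, while the ring C ketone, shielded by its α-branch and the peri-methoxy group, is expected to react much more slowly.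

Step 5
Reactants: 11 (1S,4R)-5-methoxy-4-[(2RS)-8-methoxy-1-oxo-1,2,3,4-tetrahydronaphthalen-2-yl]-1,2,3,4-tetrahydronaphthalen-1-ol
Product: 15 (1S,4R)-4-(1-hydroxy-8-methoxynaphthalen-2-yl)-5-methoxy-1,2,3,4-tetrahydronaphthalen-1-ol, via selanyl ketone 12 (not isolated), via selenoxide 13 (not isolated), via naphthalenone tautomer 14 (not isolated)
Conditions: LDA (2.2 equiv), THF, −78 °C; PhSeBr (1.1 equiv), −78 °C; then mCPBA (1.05 equiv), CH2Cl2, −78 °C → rt
Reagents that add atoms: none
Why: Reich α-selenenylation/selenoxide syn-elimination, in which the dianion (C1 alkoxide, C2' enolate) is selenenylated at C2', oxidation at selenium is followed by syn-elimination into the C3' methylene (elimination toward C4 would give a strained tetrasubstituted exocyclic alkene next to the peri-OMe group), and the resulting naphthalen-1(4H)-one tautomerises to the naphthol, which removes the C2' stereocentre and leaves C1 and C4 untouched.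

**Compound list**

1 | 8-methoxy-3,4-dihydronaphthalen-1(2H)-one (8-methoxy-1-tetralone) | COc1cccc2CCCC(=O)c12 | starting material
2 | 2-bromo-6-methoxybenzaldehyde | COc1cccc(Br)c1C=O | starting material
3 | (E)-2-[(2-bromo-6-methoxyphenyl)methylidene]-8-methoxy-3,4-dihydronaphthalen-1(2H)-one | COc1cccc2CC/C(=C\c3c(Br)cccc3OC)C(=O)c12 | intermediate
4 | (E)-8-methoxy-2-{[2-methoxy-6-(4,4,5,5-tetramethyl-1,3,2-dioxaborolan-2-yl)phenyl]methylidene}-3,4-dihydronaphthalen-1(2H)-one | COc1cccc2CC/C(=C\c3c(B4OC(C)(C)C(C)(C)O4)cccc3OC)C(=O)c12 | intermediate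
5 | (1-ethoxycyclopropoxy)trimethylsilane | CCOC1(CC1)O[Si](C)(C)C | starting material
6 | cyclopropanone | O=C1CC1 | intermediate
7 | rhodium(I) 1-arylcyclopropan-1-olate derived from 4 (aryl carbon C8a bonded to the carbinol carbon; diene ligand on Rh omitted) | COc1cccc2CC/C(=C\c3c(C4(O[Rh])CC4)cccc3OC)C(=O)c12 | intermediate
8 | 3-rhodiopropanoyl arene (β-keto alkylrhodium, Rh on C3; diene ligand omitted) | COc1cccc2CC/C(=C\c3c(C(=O)CC[Rh])cccc3OC)C(=O)c12 | intermediate
9 | rhodium enolate of the ring C ketone after ring closure, (4R) (diene ligand omitted) | COc1cccc2c1[C@@H](C1=C(O[Rh])c3c(OC)cccc3CC1)CCC2=O | intermediate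
10 | (4R)-5-methoxy-4-[(2RS)-8-methoxy-1-oxo-1,2,3,4-tetrahydronaphthalen-2-yl]-3,4-dihydronaphthalen-1(2H)-one | COc1cccc2c1[C@@H](C1CCc3cccc(OC)c3C1=O)CCC2=O | intermediate
11 | (1S,4R)-5-methoxy-4-[(2RS)-8-methoxy-1-oxo-1,2,3,4-tetrahydronaphthalen-2-yl]-1,2,3,4-tetrahydronaphthalen-1-ol | COc1cccc2c1[C@@H](C1CCc3cccc(OC)c3C1=O)CC[C@@H]2O | intermediate
12 | 2'-(phenylselanyl) derivative of 11 (SePh on C2'; C1 and C4 as in 11) | COc1cccc2c1[C@@H](C1([Se]c3ccccc3)CCc3cccc(OC)c3C1=O)CC[C@@H]2O | intermediate
13 | selenoxide of 12 | COc1cccc2c1[C@@H](C1([Se](=O)c3ccccc3)CCc3cccc(OC)c3C1=O)CC[C@@H]2O | intermediate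
14 | 2-substituted 8-methoxynaphthalen-1(4H)-one (keto tautomer of 15; C1 and C4 as in 11) | COc1cccc2c1[C@@H](C1=CCc3cccc(OC)c3C1=O)CC[C@@H]2O | intermediate
15 | (1S,4R)-4-(1-hydroxy-8-methoxynaphthalen-2-yl)-5-methoxy-1,2,3,4-tetrahydronaphthalen-1-ol | COc1cccc2c1[C@@H](c1ccc3cccc(OC)c3c1O)CC[C@@H]2O | target

**Step count and risk assessment**

Total step count: 5. Longest linear sequence: 5 steps (from 1 or 2 to 15).

Steps most likely to fail:

Step 3 (Proposed new method). The alkylrhodium may undergo β-hydride elimination or protonolysis before it inserts the enone, which would give ring-opened aryl vinyl or aryl ethyl ketones. The boronate may be protodeboronated, or the ligand may discriminate the enone faces poorly. The fallback uses known chemistry, sets out from 2 and comes back at 15. Commercial 8-methoxynaphthalen-1-ol is converted into its bromomagnesium salt (EtMgBr, toluene) and added to 2 in a chelation-directed Casiraghi ortho-hydroxyalkylation, which should give racemic 2-[(2-bromo-6-methoxyphenyl)(hydroxy)methyl]-8-methoxynaphthalen-1-ol F1. Sodium p-toluenesulfinate in formic acid exchanges the benzylic hydroxyl for sulfinate to give the bench-stable sulfone F2. With Cs2CO3, F2 releases the ortho-quinone methide (possible because the free 1'-OH is ortho to the benzylic carbon). An aminoindanol-derived chiral triazolium carbene and acrolein should convert it, by the known homoenolate [4+3] annulation, into the lactone (5R)-5-(2-bromo-6-methoxyphenyl)-11-methoxy-4,5-dihydronaphtho[1,2-b]oxepin-2(3H)-one F3; this forms C3–C4 and the C4 stereocentre and parks C1 on the naphthol oxygen. Bromine–lithium exchange (t-BuLi, THF, −100 °C) then lets the aryllithium on C8a attack the aryl ester across the ring (Parham cycliacylation), releasing the naphthol and giving (4R)-4-(1-hydroxy-8-methoxynaphthalen-2-yl)-5-methoxy-3,4-dihydronaphthalen-1(2H)-one F4. Transfer hydrogenation under the conditions of step 4 gives 15.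

Step 5. The syn-elimination may run in the wrong direction (into C4, which would erase the stereocentre), the hindered ketone may enolise incompletely beside the alkoxide, or the peracid may oxidise the electron-rich naphthol. The fallback sets out from 11 and comes back at 15. It replaces the selenium chemistry on the free alcohol by a palladium enolate β-hydride elimination on a protected substrate. The C1 hydroxyl is silylated (TBSOTf, 2,6-lutidine) to give the TBS ether of 11 F5. The ring C ketone is converted into its trimethylsilyl enol ether F6 (TMSOTf, Et3N). Saegusa–Ito oxidation (Pd(OAc)2, MeCN) with tautomerisation should give the TBS ether of 15 F7, and TBAF gives 15.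

Step 4. Site selectivity may be lost (the ring C carbonyl is reduced as well), or catalyst control of the C1 face may be incomplete against the bias of the C4 substituent. The fallback sets out from 10 and comes back at 15. It differentiates the ketones by protection and moves the reduction to the end, where only one carbonyl is left. The less hindered ring B ketone is ketalised (ethylene glycol, TsOH, benzene, Dean–Stark) to give the mono-dioxolane of 10 F8. Ring C is then aromatised by the protocol of step 5 (LDA 1.1 equiv; PhSeBr; mCPBA) through the 2'-(phenylselanyl) ketal F9 to the naphthol ketal F10. Aqueous HCl in acetone releases the ketone F4 already described, and transfer hydrogenation as in step 4 gives 15.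

**Further compounds**

F1 | step 3 | 2-[(2-bromo-6-methoxyphenyl)(hydroxy)methyl]-8-methoxynaphthalen-1-ol (racemic) | COc1cccc(Br)c1C(O)c1ccc2cccc(OC)c2c1O
F2 | step 3 | 2-[(2-bromo-6-methoxyphenyl)(4-methylbenzenesulfonyl)methyl]-8-methoxynaphthalen-1-ol (racemic) | COc1cccc(Br)c1C(c1ccc2cccc(OC)c2c1O)S(=O)(=O)c1ccc(C)cc1
F3 | step 3 | (5R)-5-(2-bromo-6-methoxyphenyl)-11-methoxy-4,5-dihydronaphtho[1,2-b]oxepin-2(3H)-one | COc1cccc(Br)c1[C@@H]1CCC(=O)Oc2c1ccc1cccc(OC)c12
F4 | step 3 | (4R)-4-(1-hydroxy-8-methoxynaphthalen-2-yl)-5-methoxy-3,4-dihydronaphthalen-1(2H)-one | COc1cccc2c1[C@@H](c1ccc3cccc(OC)c3c1O)CCC2=O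
F5 | step 5 | tert-butyldimethylsilyl ether of 11 (silyl on the C1 oxygen) | COc1cccc2c1[C@@H](C1CCc3cccc(OC)c3C1=O)CC[C@@H]2O[Si](C)(C)C(C)(C)C
F6 | step 5 | trimethylsilyl enol ether of F5 (C1'–OTMS, C1'=C2') | COc1cccc2c1[C@@H](C1=C(O[Si](C)(C)C)c3c(OC)cccc3CC1)CC[C@@H]2O[Si](C)(C)C(C)(C)C
F7 | step 5 | tert-butyldimethylsilyl ether of 15 (silyl on the C1 oxygen) | COc1cccc2c1[C@@H](c1ccc3cccc(OC)c3c1O)CC[C@@H]2O[Si](C)(C)C(C)(C)C
F8 | step 4 | mono-dioxolane of 10 (ethylene ketal at C1 of ring B) | COc1cccc2c1[C@@H](C1CCc3cccc(OC)c3C1=O)CCC21OCCO1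
F9 | step 4 | 2'-(phenylselanyl) derivative of F8 | COc1cccc2c1[C@@H](C1([Se]c3ccccc3)CCc3cccc(OC)c3C1=O)CCC21OCCO1
F10 | step 4 | ethylene ketal of F4 | COc1cccc2c1[C@@H](c1ccc3cccc(OC)c3c1O)CCC21OCCO1
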